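Time does little in Wednesday's run: Z stands at 36.6 % after 3.00 h and 39.0 % after 40.0 h. The flask winter, on the same recipe, runs longer still, so its Z is read as a plateau.

| setting | Wednesday's | Monday's | winter | summer | dusk | autumn |
|---|---|---|---|---|---|---|
| D | 0.10 M | 0.10 M | 0.10 M | 0.10 M | 0.10 M | 0.10 M (fed, over 12 h) |
| Q | 1 equiv | 2 equiv | 1.00 equiv | 1.00 equiv (fed, over 12 h) | 1.00 equiv | 1.00 equiv |
| temperature | 20 °C | 20 °C | 20 °C |  |  | 20 °C |
| remark | run made earlier | run made earlier | everything together at the start | the addition at −10 °C, then warmed to 20 °C; the feed brings no volume worth counting | everything together at the start at −10 °C, warmed to 20 °C at 12 h | all else is in the flask from the start; the feed brings no volume worth counting |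
| time |  |  | 2.5 d | 2.5 d | 2.5 d | 2.5 d |

- Wednesday's (time / h: Z / %): 3.00: 36.6; 4.00: 38.2; 6.00: 37.8; 10.0: 37.0; 15.0: 38.1; 25.0: 38.2; 40.0: 39.0
- Monday's (time / h: Z / %): 0.333: 54.6; 1.00: 67.8; 1.50: 68.9; 2.50: 71.1; 4.00: 72.7; 5.00: 70.6; 6.00: 71.5

(readings scatter by 1 percentage point)

- the best flask by amount of Z, in percent of the D charged; "all alike" if 1.5 percentage points covers them all (winter / summer / dusk / autumn / all alike)
- amount of Z at the end, in percent of the D charged, winter
- amount of Z at the end, in percent of the D charged, summer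
- amount of Z at the end, in percent of the D charged, dusk
- amount of Z at the end, in percent of the D charged, autumn

A balance of Q, taken as the limiting reagent, splits the charge into Q that made Z and Q that went elsewhere. Folded into one number, with Z and Q both counted per D charged:

φ = Z at the plateau / Q charged = 39.0 % / 1 equiv = 0.390

So φ, the share of the charged Q that ends as Z, is read from Wednesday's run. This reckoning then gives winter, which repeats that recipe:

Z = φ × 1.00 equiv = 39.0 %

The test is Monday's run. The same φ promises 78.0 % there, but the reading is 71.5 %, a gap of 6.5 percentage points, more than the scatter of 1 point. Monday's own φ, read the same way, is 0.357, so Wednesday's φ does not carry to Monday's charge of Q. The earlier runs hold no cold and no feed, so φ for summer, dusk and autumn has no reading here.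

The forecast gives winter 38 % (36.5 % to 39.5 %), summer 42 % (28 % to 58 %), dusk 41 % (28 % to 55 %) and autumn 5 % (2 % to 22 %), with summer best. Its ground: “selectivity depends only on D, so feeding Q changes little”.

The flasks give winter 38.6 %, summer 43.0 %, dusk 53.4 % and autumn 24.5 %; dusk holds the most Z.

    D + Q → Z (k = 0.00578 M⁻¹ s⁻¹, Ea = 66.0 kJ mol⁻¹)
    D + Q → X, rate k2*[D] as long as [Q] is above zero (k = 2.49 × 10⁻⁴ s⁻¹, Ea = 91.0 kJ mol⁻¹)
    2 Q → L (k = 1.81 × 10⁻⁴ M⁻¹ s⁻¹, Ea = 58.0 kJ mol⁻¹)
    Q ⇌ E (K = 1.09, k = 2.24 × 10⁻⁴ s⁻¹, Ea = 94.0 kJ mol⁻¹, ΔH = −4.00 kJ mol⁻¹)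
    2 D → G (k = 1.45 × 10⁻⁷ M⁻¹ s⁻¹, Ea = 77.0 kJ mol⁻¹)
    (constants at 20 °C)

Dusk's φ is 0.534, above Wednesday's 0.390. Wednesday's run with only the temperature changed to dusk's gives 53.4 %; with only the time changed, 38.6 %. Autumn's φ is 0.245, below Wednesday's. Carried to the neighbouring flask, autumn with 2.50 equiv of Q:

Z = 0.245 × 2.50 equiv = 61.2 %

That neighbour holds 55.7 % of Z after 2.50 d, with D at 0 % and Q at 6.18 % of its charge.

The earlier runs and the new flask are calculated on assumed constants; noise was put on by code.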